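The lactone ring (O1, C2, C3, C4, C5) is treated as a hydrolysed and reduced 2-ethoxyfuran, and that furan is made from another aromatic ring. 5-Ethoxy-4-methyloxazole adds across its C2 and C5 to an aryl ynone in a Diels–Alder reaction; loss of acetonitrile then leaves a 2-ethoxy-3-aroyl-4-benzylfuran. One operation thus forms the C4–C5 and C2–C3 bonds of the lactone: the oxazole supplies C5, O1 and the carbonyl carbon C2, the alkyne supplies C3 and C4 with both aryl side chains. The aroyl group activates the alkyne, fixes the regiochemistry and is the latent syringyl CH2. Hydrolysis, asymmetric conjugate reduction, face-selective hydroxylation and hydrogenolysis complete the route.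

Key step: step 4

Remark: the target is (3S,4R); the two arylmethyl groups are cis on the lactone and the C3 hydroxyl is trans to the C4 arylmethyl group. Lactone numbering O1, C2 (C=O), C3, C4, C5 is used throughout.
Assumption: the p-tol-BINAP enantiomer is chosen to deliver hydride to the required face of C4 in step 6.
Assumption: compounds 1, 2, 5 and 9 are taken as commercial.

Step 1
Reactants: 1 1-(benzyloxy)-4-bromo-2-methoxybenzene; 2 methoxyallene
Product: 4 1-(benzyloxy)-2-methoxy-4-(prop-2-yn-1-yl)benzene, via aryl Grignard reagent 3 (not isolated)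
Conditions: Mg, THF, 45 °C; then 2, CuBr (5 mol %), THF, 0 °C to rt
Reagents that add atoms: none
Why: Copper-catalysed SN2′ substitution of an alkoxyallene by a Grignard reagent: the aryl group adds to the CH2 terminus of 2 and methoxide leaves, which should give the terminal 3-arylpropyne directly.

Step 2
Reactants: 4 1-(benzyloxy)-2-methoxy-4-(prop-2-yn-1-yl)benzene; 5 4-(benzyloxy)-3,5-dimethoxybenzaldehyde
Product: 7 racemic 1-[4-(benzyloxy)-3,5-dimethoxyphenyl]-4-[4-(benzyloxy)-3-methoxyphenyl]but-2-yn-1-ol, via lithium acetylide 6 (not isolated)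
Conditions: n-BuLi, THF, −78 °C; then 5, −78 to 0 °C
Reagents that add atoms: none
Why: Lithium acetylide 1,2-addition to an aryl aldehyde; at −78 °C the sp C–H is removed in preference to the benzylic propargylic C–H, and the racemic carbinol is immaterial because it is oxidised next.

Step 3
Reactants: 7 racemic 1-[4-(benzyloxy)-3,5-dimethoxyphenyl]-4-[4-(benzyloxy)-3-methoxyphenyl]but-2-yn-1-ol
Product: 8 1-[4-(benzyloxy)-3,5-dimethoxyphenyl]-4-[4-(benzyloxy)-3-methoxyphenyl]but-2-yn-1-one
Conditions: MnO2, CH2Cl2, rt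
Reagents that add atoms: none
Why: MnO2 oxidation of a benzylic propargylic alcohol under neutral, non-basic conditions, so the ynone should not isomerise to the allenyl ketone.

Step 4
Reactants: 8 1-[4-(benzyloxy)-3,5-dimethoxyphenyl]-4-[4-(benzyloxy)-3-methoxyphenyl]but-2-yn-1-one; 9 5-ethoxy-4-methyl-1,3-oxazole
Product: 11 {4-{[4-(benzyloxy)-3-methoxyphenyl]methyl}-2-ethoxyfuran-3-yl}[4-(benzyloxy)-3,5-dimethoxyphenyl]methanone, via oxazanorbornadiene cycloadduct 10 (not isolated)
Conditions: 9 (3 equiv), toluene, 110 °C, sealed tube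
Reagents that add atoms: none
Why: A normal-demand (4+2) cycloaddition of the 2-azadiene of 9 (C2=N3–C4=C5) to the electron-poor triple bond of 8 should give the 7-oxa-2-azabicyclo[2.2.1]heptadiene 10, and a retro-(4+2) cycloreversion then expels N3 and C4 with its methyl group as acetonitrile, leaving the aromatic furan. The closest known reaction type is the oxazole–alkyne Diels–Alder/retro-Diels–Alder furan synthesis with acetylenic ketones, together with the Kondrat'eva chemistry of 5-alkoxyoxazoles. The furan ring is closed by a concerted suprafacial cycloaddition that joins oxazole C2 to the benzyl-bearing alkyne carbon and oxazole C5 to the acyl-bearing alkyne carbon, and the five-membered ring is what remains after the cycloreversion. No stereocentre is set, since the two bridgehead centres of 10 are lost on aromatisation. The selectivity needed is regiochemical: the 5-ethoxy donor places the larger HOMO coefficient on the remote terminus C2, which pairs with the β-carbon of the ynone, so the aroyl group ends next to the ethoxy-bearing carbon, the same orientation that puts acceptor groups at C4 of the pyridinols formed from this oxazole. The ketone activates an otherwise inert dialkylalkyne and is the latent CH2 of the syringylmethyl group.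

Step 5
Reactants: 11 {4-{[4-(benzyloxy)-3-methoxyphenyl]methyl}-2-ethoxyfuran-3-yl}[4-(benzyloxy)-3,5-dimethoxyphenyl]methanone
Product: 12 3-[4-(benzyloxy)-3,5-dimethoxybenzoyl]-4-{[4-(benzyloxy)-3-methoxyphenyl]methyl}furan-2(5H)-one
Conditions: 2 M HCl, THF, 50 °C
Reagents that add atoms: water, O
Why: Acid hydrolysis of a vinylogous ester (2-alkoxyfuran to butenolide): O-protonation of the aroyl group, addition of water at C2, loss of ethanol and ketonisation at C5 should give the conjugated furan-2(5H)-one.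

Step 6
Reactants: 12 3-[4-(benzyloxy)-3,5-dimethoxybenzoyl]-4-{[4-(benzyloxy)-3-methoxyphenyl]methyl}furan-2(5H)-one
Product: 13 (3R,4S)-3-[4-(benzyloxy)-3,5-dimethoxybenzoyl]-4-{[4-(benzyloxy)-3-methoxyphenyl]methyl}oxolan-2-one
Conditions: Cu(OAc)2·H2O (5 mol %), p-tol-BINAP (5 mol %, enantiomer selected for the 4S lactone), (EtO)2MeSiH (2 equiv), t-BuOH (1.5 equiv), toluene, 0 °C
Reagents that add atoms: none
Why: CuH-catalysed asymmetric conjugate reduction, as established for β,β-disubstituted butenolides and enones: the ligated CuH delivers hydride to C4 of the doubly activated alkene on the face chosen by the chiral bisphosphine, t-BuOH protonates the enolate, and the labile C3 centre settles trans to the C4 substituent.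

Step 7
Reactants: 13 (3R,4S)-3-[4-(benzyloxy)-3,5-dimethoxybenzoyl]-4-{[4-(benzyloxy)-3-methoxyphenyl]methyl}oxolan-2-one
Product: 14 (3R,4R)-3-[4-(benzyloxy)-3,5-dimethoxybenzoyl]-4-{[4-(benzyloxy)-3-methoxyphenyl]methyl}-3-hydroxyoxolan-2-one
Conditions: DMDO (1.2 equiv), Ni(acac)2 (5 mol %), acetone, 0 °C
Reagents that add atoms: dimethyldioxirane (DMDO), CC1(C)OO1
Why: Electrophilic α-hydroxylation of a 1,3-dicarbonyl compound through its planar nickel enolate: the dioxirane should attack the face opposite the C4 arylmethyl group, so the hydroxyl ends trans to it and the aroyl group cis, whatever the C3 configuration of 13 was.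

Step 8
Reactants: 14 (3R,4R)-3-[4-(benzyloxy)-3,5-dimethoxybenzoyl]-4-{[4-(benzyloxy)-3-methoxyphenyl]methyl}-3-hydroxyoxolan-2-one
Product: 16 (3S,4R)-3-hydroxy-3-[(4-hydroxy-3,5-dimethoxyphenyl)methyl]-4-[(4-hydroxy-3-methoxyphenyl)methyl]oxolan-2-one, via debenzylated hydroxy ketone 15 (not isolated)
Conditions: H2 (3 atm), 10% Pd/C, AcOH, HClO4 (cat.), rt
Reagents that add atoms: none
Why: Hydrogenolysis: the two benzyl ethers should cleave first, then the aryl ketone, activated by its para-hydroxyl, is reduced through the benzylic alcohol to CH2 under acid, while the tertiary non-benzylic C3–OH and both stereocentres are untouched (the C3 descriptor changes from R to S only through the change in substituent priority).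

Compound list
1 | 1-(benzyloxy)-4-bromo-2-methoxybenzene | COc1cc(Br)ccc1OCc1ccccc1 | starting material
2 | methoxyallene (1-methoxypropa-1,2-diene) | COC=C=C | starting material
3 | [4-(benzyloxy)-3-methoxyphenyl]magnesium bromide | COc1cc([Mg]Br)ccc1OCc1ccccc1 | intermediate
4 | 1-(benzyloxy)-2-methoxy-4-(prop-2-yn-1-yl)benzene | C#CCc1ccc(OCc2ccccc2)c(OC)c1 | intermediate
5 | 4-(benzyloxy)-3,5-dimethoxybenzaldehyde | COc1cc(C=O)cc(OC)c1OCc1ccccc1 | starting material
6 | {3-[4-(benzyloxy)-3-methoxyphenyl]prop-1-yn-1-yl}lithium | [Li]C#CCc1ccc(OCc2ccccc2)c(OC)c1 | intermediate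
7 | racemic 1-[4-(benzyloxy)-3,5-dimethoxyphenyl]-4-[4-(benzyloxy)-3-methoxyphenyl]but-2-yn-1-ol | OC(C#CCc1ccc(OCc2ccccc2)c(OC)c1)c1cc(OC)c(OCc2ccccc2)c(OC)c1 | intermediate
8 | 1-[4-(benzyloxy)-3,5-dimethoxyphenyl]-4-[4-(benzyloxy)-3-methoxyphenyl]but-2-yn-1-one | O=C(C#CCc1ccc(OCc2ccccc2)c(OC)c1)c1cc(OC)c(OCc2ccccc2)c(OC)c1 | intermediate
9 | 5-ethoxy-4-methyl-1,3-oxazole | CCOc1ocnc1C | starting material
10 | racemic [4-ethoxy-3-methyl-6-{[4-(benzyloxy)-3-methoxyphenyl]methyl}-7-oxa-2-azabicyclo[2.2.1]hepta-2,5-dien-5-yl][4-(benzyloxy)-3,5-dimethoxyphenyl]methanone | CCOC12OC(N=C1C)C(Cc1ccc(OCc3ccccc3)c(OC)c1)=C2C(=O)c1cc(OC)c(OCc2ccccc2)c(OC)c1 | intermediate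
11 | {4-{[4-(benzyloxy)-3-methoxyphenyl]methyl}-2-ethoxyfuran-3-yl}[4-(benzyloxy)-3,5-dimethoxyphenyl]methanone | CCOc1occ(Cc2ccc(OCc3ccccc3)c(OC)c2)c1C(=O)c1cc(OC)c(OCc2ccccc2)c(OC)c1 | intermediate
12 | 3-[4-(benzyloxy)-3,5-dimethoxybenzoyl]-4-{[4-(benzyloxy)-3-methoxyphenyl]methyl}furan-2(5H)-one | O=C1OCC(Cc2ccc(OCc3ccccc3)c(OC)c2)=C1C(=O)c1cc(OC)c(OCc2ccccc2)c(OC)c1 | intermediate
13 | (3R,4S)-3-[4-(benzyloxy)-3,5-dimethoxybenzoyl]-4-{[4-(benzyloxy)-3-methoxyphenyl]methyl}oxolan-2-one | COc1cc(C[C@@H]2COC(=O)[C@H]2C(=O)c2cc(OC)c(OCc3ccccc3)c(OC)c2)ccc1OCc1ccccc1 | intermediate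
14 | (3R,4R)-3-[4-(benzyloxy)-3,5-dimethoxybenzoyl]-4-{[4-(benzyloxy)-3-methoxyphenyl]methyl}-3-hydroxyoxolan-2-one | COc1cc(C[C@@H]2COC(=O)[C@]2(O)C(=O)c2cc(OC)c(OCc3ccccc3)c(OC)c2)ccc1OCc1ccccc1 | intermediate
15 | (3R,4R)-3-hydroxy-3-(4-hydroxy-3,5-dimethoxybenzoyl)-4-[(4-hydroxy-3-methoxyphenyl)methyl]oxolan-2-one | COc1cc(C[C@@H]2COC(=O)[C@]2(O)C(=O)c2cc(OC)c(O)c(OC)c2)ccc1O | intermediate
16 | (3S,4R)-3-hydroxy-3-[(4-hydroxy-3,5-dimethoxyphenyl)methyl]-4-[(4-hydroxy-3-methoxyphenyl)methyl]oxolan-2-one | COc1cc(C[C@@H]2COC(=O)[C@]2(O)Cc2cc(OC)c(O)c(OC)c2)ccc1O | target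

Total step count: 8. Longest linear sequence: 8 steps (1 to 16).

Steps most likely to fail

Step 6. The copper enolate of the β-keto lactone is a stable chelate and may hold the catalyst; the acidic C5–H of 12 may quench the hydride as the furanolate; facial discrimination at a tetrasubstituted alkene may be low; 1,2-reduction of the aryl ketone may compete. The fallback sets out from 12 and comes back at 14. The alkene is reduced without stereocontrol by the Hantzsch ester (diethyl 2,6-dimethyl-1,4-dihydropyridine-3,5-dicarboxylate, toluene, 60 °C), which should give 13 together with its enantiomer (3S,4R)-3-[4-(benzyloxy)-3,5-dimethoxybenzoyl]-4-{[4-(benzyloxy)-3-methoxyphenyl]methyl}oxolan-2-one F1. Hydroxylation under the conditions of step 7 should then give 14 together with its enantiomer (3S,4S)-3-[4-(benzyloxy)-3,5-dimethoxybenzoyl]-4-{[4-(benzyloxy)-3-methoxyphenyl]methyl}-3-hydroxyoxolan-2-one F2. The two are separated by preparative chromatography on a chiral stationary phase (amylose tris(3,5-dimethylphenylcarbamate)), and 14 goes on to step 8.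

Step 4. Heat or the weakly basic oxazole may isomerise the propargylic ynone 8 to the allenyl ketone, Michael-type oligomerisation may consume it, or regiocontrol in the cycloaddition may be lost. The fallback sets out from 4 and 5 and comes back at 12; it gives up the furan and closes the butenolide by acylation and condensation. Alkyne 4 is oxidised with 8-methylquinoline N-oxide under Ph3PAuNTf2 catalysis in AcOH/1,2-dichloroethane to 1-acetoxy-3-[4-(benzyloxy)-3-methoxyphenyl]propan-2-one F3, and methanolysis (K2CO3, MeOH, 0 °C) gives 1-[4-(benzyloxy)-3-methoxyphenyl]-3-hydroxypropan-2-one F4. Aldehyde 5 with ethyl diazoacetate and SnCl2 (Roskamp reaction) gives ethyl 3-[4-(benzyloxy)-3,5-dimethoxyphenyl]-3-oxopropanoate F5. Heating F4 with F5 (DMAP, toluene, reflux, removal of ethanol) should give 3-[4-(benzyloxy)-3-methoxyphenyl]-2-oxopropyl 3-[4-(benzyloxy)-3,5-dimethoxyphenyl]-3-oxopropanoate F6, which closes to 12 by intramolecular Knoevenagel condensation (piperidinium acetate, toluene, reflux).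

Step 8. Hydrogenolysis of the hindered ketone may stop at the benzylic carbinol, and under acid that carbinol may undergo retro-aldol cleavage or a 1,2-shift at the benzylic cation. The fallback sets out from 14 and comes back at 16; it separates ketone removal from debenzylation. NaBH4 (MeOH/THF, −20 °C) reduces the ketone to (3R,4R)-3-{[4-(benzyloxy)-3,5-dimethoxyphenyl](hydroxy)methyl}-4-{[4-(benzyloxy)-3-methoxyphenyl]methyl}-3-hydroxyoxolan-2-one F7 (carbinol epimers). Ionic deoxygenation of this electron-rich benzylic alcohol (Et3SiH, BF3·OEt2, CH2Cl2, −40 °C) should give (3S,4R)-3-{[4-(benzyloxy)-3,5-dimethoxyphenyl]methyl}-4-{[4-(benzyloxy)-3-methoxyphenyl]methyl}-3-hydroxyoxolan-2-one F8. Neutral hydrogenolysis (H2, 10% Pd/C, EtOAc, rt) then gives 16.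

Further compounds
F1 | step 6 | (3S,4R)-3-[4-(benzyloxy)-3,5-dimethoxybenzoyl]-4-{[4-(benzyloxy)-3-methoxyphenyl]methyl}oxolan-2-one | COc1cc(C[C@H]2COC(=O)[C@@H]2C(=O)c2cc(OC)c(OCc3ccccc3)c(OC)c2)ccc1OCc1ccccc1
F2 | step 6 | (3S,4S)-3-[4-(benzyloxy)-3,5-dimethoxybenzoyl]-4-{[4-(benzyloxy)-3-methoxyphenyl]methyl}-3-hydroxyoxolan-2-one | COc1cc(C[C@H]2COC(=O)[C@@]2(O)C(=O)c2cc(OC)c(OCc3ccccc3)c(OC)c2)ccc1OCc1ccccc1
F3 | step 4 | 1-acetoxy-3-[4-(benzyloxy)-3-methoxyphenyl]propan-2-one | CC(=O)OCC(=O)Cc1ccc(OCc2ccccc2)c(OC)c1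
F4 | step 4 | 1-[4-(benzyloxy)-3-methoxyphenyl]-3-hydroxypropan-2-one | OCC(=O)Cc1ccc(OCc2ccccc2)c(OC)c1
F5 | step 4 | ethyl 3-[4-(benzyloxy)-3,5-dimethoxyphenyl]-3-oxopropanoate | CCOC(=O)CC(=O)c1cc(OC)c(OCc2ccccc2)c(OC)c1
F6 | step 4 | 3-[4-(benzyloxy)-3-methoxyphenyl]-2-oxopropyl 3-[4-(benzyloxy)-3,5-dimethoxyphenyl]-3-oxopropanoate | O=C(CC(=O)c1cc(OC)c(OCc2ccccc2)c(OC)c1)OCC(=O)Cc1ccc(OCc2ccccc2)c(OC)c1
F7 | step 8 | (3R,4R)-3-{[4-(benzyloxy)-3,5-dimethoxyphenyl](hydroxy)methyl}-4-{[4-(benzyloxy)-3-methoxyphenyl]methyl}-3-hydroxyoxolan-2-one | COc1cc(C[C@@H]2COC(=O)[C@]2(O)C(O)c2cc(OC)c(OCc3ccccc3)c(OC)c2)ccc1OCc1ccccc1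
F8 | step 8 | (3S,4R)-3-{[4-(benzyloxy)-3,5-dimethoxyphenyl]methyl}-4-{[4-(benzyloxy)-3-methoxyphenyl]methyl}-3-hydroxyoxolan-2-one | COc1cc(C[C@@H]2COC(=O)[C@]2(O)Cc2cc(OC)c(OCc3ccccc3)c(OC)c2)ccc1OCc1ccccc1
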